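**Plan**
Labels: C7 = ArCH–O, C8 = CH carrying C9H2OH, O3'/O4' = ring oxygens on C7/C8, C1' = arene carbon carrying the enal (O3' meta, O4' para to it).
Cuts: first the phenol O–Si bond and the enal C=C (Wittig). Next C9 and the carbon on C1' go back to esters, and last the dioxane ring is cut at C7–C8 and C8–O4'.
Enabling feature: lifting C8–C9 out of the six-membered O3'–C7–C8–O4' ring leaves C7 bonded to both catechol oxygens. That is a 2-aryl-1,3-benzodioxole (the catechol acetal of syringaldehyde), and the excised CH–CO2Et unit is ethyl diazoacetate. C7 is an ionisable benzylic acetal carbon, and the C1' ester distinguishes O4' (leaving group) from O3' (donor).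
Forward order: silylation, closure of the five-membered acetal ring on methyl 3,4-dihydroxybenzoate, one-carbon expansion to the 1,4-dioxane, double ester reduction, benzylic oxidation, two-carbon olefination, desilylation.
Stereochemistry: C7 (S) comes from a chiral Sc(OTf)3/N,N'-dioxide catalyst acting on a planar cation common to both acetal enantiomers. C8 (S in the target) is relayed from C7 as the trans relationship in the ring closure, and the E-alkene comes from the stabilised ylide.

Key step: step 3

Assumption: the sense of induction of the Sc(OTf)3/N,N'-dioxide catalyst on an acetal-derived cation cannot be foretold, so the ligand antipode (from L- or D-pipecolic acid) that leads to the 7S series is taken to be the one used.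

Step 1
Reactants: 1 syringaldehyde
Product: 2 3,5-dimethoxy-4-(triisopropylsilyloxy)benzaldehyde
Conditions: TIPSCl, imidazole, DMAP (cat.), DMF, rt
Reagents that add atoms: triisopropylsilyl chloride, CC(C)[Si](Cl)(C(C)C)C(C)C
Why: Standard imidazole-promoted O-silylation of a phenol; the bulky aryl silyl ether should withstand the acid of step 2, the Lewis acid of step 3 and hydride, offers no alkene or acetal for ethyl diazoacetate or the catalyst to attack, and leaves under buffered fluoride at the end.

Step 2
Reactants: 2 3,5-dimethoxy-4-(triisopropylsilyloxy)benzaldehyde; 3 methyl 3,4-dihydroxybenzoate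
Product: 5 methyl 2-[3,5-dimethoxy-4-(triisopropylsilyloxy)phenyl]-1,3-benzodioxole-5-carboxylate (racemic), via dimethyl acetal 4 (not isolated)
Conditions: HC(OMe)3, TsOH·H2O (cat.), MeOH, rt, then all volatiles stripped; 3, toluene, reflux, Soxhlet with 4 Å MS; Et3N quench
Reagents that add atoms: trimethyl orthoformate, COC(OC)OC (its methoxy groups stand in 4 only)
Why: Acid-catalysed acetalisation followed by transacetalisation, the usual entry to 2-aryl-1,3-benzodioxoles, is pulled to the cyclic acetal because the sieves take up the released methanol, and the acetal carbon forms racemic, which is harmless since step 3 erases it.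

Step 3
Reactants: 5 methyl 2-[3,5-dimethoxy-4-(triisopropylsilyloxy)phenyl]-1,3-benzodioxole-5-carboxylate (racemic); 6 ethyl diazoacetate
Product: 9 ethyl (2R,3S)-3-[3,5-dimethoxy-4-(triisopropylsilyloxy)phenyl]-6-(methoxycarbonyl)-2,3-dihydro-1,4-benzodioxine-2-carboxylate, via oxocarbenium phenoxide 7 (not isolated), via diazonium phenoxide 8 (not isolated)
Conditions: Sc(OTf)3 (10 mol %), L* (11 mol %; L* = 1,1'-(propane-1,3-diyl)bis[N-(2,6-diisopropylphenyl)piperidine-2-carboxamide] 1,1'-dioxide, single antipode), 4 Å MS, CH2Cl2, −20 °C, 6 added over 2 h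
Reagents that add atoms: none
Why: Proposed new method: Sc(OTf)3–L* binds O4' and ionises the C7–O4' bond of 5 to the aryl-stabilised oxocarbenium phenoxide 7, the nucleophilic carbon of 6 adds to C7 (new C7–C8 bond) to give diazonium phenoxide 8, and O4' then displaces N2 from C8 (new C8–O4' bond), so that CHCO2Et is formally inserted into one acetal C–O bond. The closest known reaction types are the achiral BF3·OEt2 or SnCl4 promoted insertions of diazo esters into acetal and orthoester C–O bonds, the Rh2(OAc)4 catalysed oxonium ylide [1,2]-shift that expands 2-aryl-1,3-dioxolanes to 1,4-dioxanes, and the Sc(OTf)3/N,N'-dioxide catalysed asymmetric Roskamp homologation of carbonyl compounds, none of which has been shown enantioselectively on a benzodioxole. The one new ring, the 1,4-dioxane, closes in the 6-exo-tet mode with N2 as the exocyclic leaving group. C7 is under catalyst control: both enantiomers of 5 open to the same planar cation, in which the chiral Sc-bound phenoxide sits on the ring carbon next to O3' and screens one face of C7, so the racemate should converge on the 7S configuration. C8 is relayed from C7: the diazonium centre of 8 can equilibrate by reversible proton loss to the diazo ester, and displacement with inversion should be fastest through the half-chair that holds aryl and ester pseudo-equatorial, which gives the trans (2R,3S) product. The step needs cleavage of C7–O4' rather than C7–O3', secured by the methyl ester that lies para to O4' (better phenoxide leaving group) but only meta to O3' (better donor to the cation), and it needs oxygen capture to outrun 1,2-aryl and 1,2-hydride shifts in 8, secured by the phenoxide tethered for six-ring closure and by the silyl ether, which makes the aryl ring a poorer migrating group than an alkyl ether would.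

Step 4
Reactants: 9 ethyl (2R,3S)-3-[3,5-dimethoxy-4-(triisopropylsilyloxy)phenyl]-6-(methoxycarbonyl)-2,3-dihydro-1,4-benzodioxine-2-carboxylate
Product: 10 {(2S,3S)-3-[3,5-dimethoxy-4-(triisopropylsilyloxy)phenyl]-2,3-dihydro-1,4-benzodioxine-2,6-diyl}dimethanol
Conditions: LiAlH4, THF, 0 °C; aq. potassium sodium tartrate
Reagents that add atoms: none
Why: LiAlH4 ester reduction, long used on 3-aryl-1,4-benzodioxane-2-carboxylates, adds hydride much faster than it enolises C8, so both stereocentres are carried through unchanged (the C8 descriptor turns from R to S only because CH2OH ranks below C7).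

Step 5
Reactants: 10 {(2S,3S)-3-[3,5-dimethoxy-4-(triisopropylsilyloxy)phenyl]-2,3-dihydro-1,4-benzodioxine-2,6-diyl}dimethanol
Product: 11 (2S,3S)-3-[3,5-dimethoxy-4-(triisopropylsilyloxy)phenyl]-2-(hydroxymethyl)-2,3-dihydro-1,4-benzodioxine-6-carbaldehyde
Conditions: activated MnO2 (excess), CH2Cl2, rt
Reagents that add atoms: none
Why: Chemoselective MnO2 oxidation takes only the benzylic alcohol, which is activated by the para oxygen O4', while the saturated primary C9 alcohol and the silyl-masked phenol are inert to this reagent.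

Step 6
Reactants: 11 (2S,3S)-3-[3,5-dimethoxy-4-(triisopropylsilyloxy)phenyl]-2-(hydroxymethyl)-2,3-dihydro-1,4-benzodioxine-6-carbaldehyde; 12 (triphenylphosphoranylidene)acetaldehyde
Product: 13 (2E)-3-{(2S,3S)-3-[3,5-dimethoxy-4-(triisopropylsilyloxy)phenyl]-2-(hydroxymethyl)-2,3-dihydro-1,4-benzodioxin-6-yl}prop-2-enal
Conditions: 12 (1.2 equiv), toluene, 80 °C
Reagents that add atoms: none
Why: Wittig olefination with the stabilised formylmethylene ylide needs no added base, tolerates the free alcohol, touches neither stereocentre and gives the E-enal as stabilised ylides do.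

Step 7
Reactants: 13 (2E)-3-{(2S,3S)-3-[3,5-dimethoxy-4-(triisopropylsilyloxy)phenyl]-2-(hydroxymethyl)-2,3-dihydro-1,4-benzodioxin-6-yl}prop-2-enal
Product: 14 (2E)-3-[(2S,3S)-3-(4-hydroxy-3,5-dimethoxyphenyl)-2-(hydroxymethyl)-2,3-dihydro-1,4-benzodioxin-6-yl]prop-2-enal (target, 7S,8S)
Conditions: TBAF, AcOH (1:1), THF, 0 °C
Reagents that add atoms: none
Why: Fluoride cleavage of an aryl silyl ether is fast at low temperature, and the acetic acid buffer protonates the phenoxide at once, so that neither quinone methide formation at C7 (expulsion of O3') nor addition to the enal should set in and both stereocentres and the E-alkene stay intact.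

**Compound list**
1 | syringaldehyde (4-hydroxy-3,5-dimethoxybenzaldehyde) | COc1cc(C=O)cc(OC)c1O | starting material
2 | 3,5-dimethoxy-4-(triisopropylsilyloxy)benzaldehyde | COc1cc(C=O)cc(OC)c1O[Si](C(C)C)(C(C)C)C(C)C | intermediate
3 | methyl 3,4-dihydroxybenzoate | COC(=O)c1ccc(O)c(O)c1 | starting material
4 | 4-(dimethoxymethyl)-2,6-dimethoxyphenyl triisopropylsilyl ether (dimethyl acetal of 2, not isolated) | COC(OC)c1cc(OC)c(O[Si](C(C)C)(C(C)C)C(C)C)c(OC)c1 | intermediate
5 | methyl 2-[3,5-dimethoxy-4-(triisopropylsilyloxy)phenyl]-1,3-benzodioxole-5-carboxylate (racemic at the acetal carbon) | COC(=O)c1ccc2OC(c3cc(OC)c(O[Si](C(C)C)(C(C)C)C(C)C)c(OC)c3)Oc2c1 | intermediate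
6 | ethyl diazoacetate | CCOC(=O)C=[N+]=[N-] | starting material
7 | ring-opened oxocarbenium phenoxide (C7=O3' cation, O4' phenoxide; drawn without the Sc centre it is bound to, not isolated) | COC(=O)c1ccc([O-])c([O+]=Cc2cc(OC)c(O[Si](C(C)C)(C(C)C)C(C)C)c(OC)c2)c1 | intermediate
8 | ethyl (3S)-2-diazonio-3-[3,5-dimethoxy-4-(triisopropylsilyloxy)phenyl]-3-[5-(methoxycarbonyl)-2-oxidophenoxy]propanoate (C8 labile, drawn without Sc, not isolated) | COC(=O)c1ccc([O-])c(O[C@@H](c2cc(OC)c(O[Si](C(C)C)(C(C)C)C(C)C)c(OC)c2)C([N+]#N)C(=O)OCC)c1 | intermediate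
9 | ethyl (2R,3S)-3-[3,5-dimethoxy-4-(triisopropylsilyloxy)phenyl]-6-(methoxycarbonyl)-2,3-dihydro-1,4-benzodioxine-2-carboxylate (trans) | COc1cc([C@@H]2Oc3cc(C(=O)OC)ccc3O[C@H]2C(=O)OCC)cc(OC)c1O[Si](C(C)C)(C(C)C)C(C)C | intermediate
10 | {(2S,3S)-3-[3,5-dimethoxy-4-(triisopropylsilyloxy)phenyl]-2,3-dihydro-1,4-benzodioxine-2,6-diyl}dimethanol | COc1cc([C@@H]2Oc3cc(CO)ccc3O[C@H]2CO)cc(OC)c1O[Si](C(C)C)(C(C)C)C(C)C | intermediate
11 | (2S,3S)-3-[3,5-dimethoxy-4-(triisopropylsilyloxy)phenyl]-2-(hydroxymethyl)-2,3-dihydro-1,4-benzodioxine-6-carbaldehyde | COc1cc([C@@H]2Oc3cc(C=O)ccc3O[C@H]2CO)cc(OC)c1O[Si](C(C)C)(C(C)C)C(C)C | intermediate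
12 | (triphenylphosphoranylidene)acetaldehyde | O=CC=P(c1ccccc1)(c1ccccc1)c1ccccc1 | starting material
13 | (2E)-3-{(2S,3S)-3-[3,5-dimethoxy-4-(triisopropylsilyloxy)phenyl]-2-(hydroxymethyl)-2,3-dihydro-1,4-benzodioxin-6-yl}prop-2-enal | COc1cc([C@@H]2Oc3cc(/C=C/C=O)ccc3O[C@H]2CO)cc(OC)c1O[Si](C(C)C)(C(C)C)C(C)C | intermediate
14 | (2E)-3-[(2S,3S)-3-(4-hydroxy-3,5-dimethoxyphenyl)-2-(hydroxymethyl)-2,3-dihydro-1,4-benzodioxin-6-yl]prop-2-enal | COc1cc([C@@H]2Oc3cc(/C=C/C=O)ccc3O[C@H]2CO)cc(OC)c1O | target

Total step count: 7. Longest linear sequence: 7 (1 → 2 → 5 → 9 → 10 → 11 → 13 → 14).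

**Steps most likely to fail**

Step 3 (new method).
- What may go wrong: the ligand-tempered Lewis acid may fail to ionise the aryl acetal. Cleavage may occur at C7–O3' as well as at C7–O4'. A 1,2-aryl or 1,2-hydride migration to the diazonium carbon may outrun capture by oxygen. Facial or cis/trans selectivity may be poor.
- Fallback: this uses known chemistry only. It forms C8–O4' by phenol alkylation and C7–O3' by benzylic substitution, sets out from 2, 3 and 6, and comes back at 9.
- Roskamp homologation of 2 with 6 (NbCl5 cat., CH2Cl2) should give ethyl 3-[3,5-dimethoxy-4-(triisopropylsilyloxy)phenyl]-3-oxopropanoate F1.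
- NBS bromination then leads to racemic ethyl 2-bromo-3-[3,5-dimethoxy-4-(triisopropylsilyloxy)phenyl]-3-oxopropanoate F2.
- The more acidic 4-OH of 3 is alkylated with it (Li2CO3, DMF) to methyl 4-({1-ethoxy-3-[3,5-dimethoxy-4-(triisopropylsilyloxy)phenyl]-1,3-dioxopropan-2-yl}oxy)-3-hydroxybenzoate F3, whose C8 centre racemises freely.
- Noyori–Ikariya transfer hydrogenation with dynamic kinetic resolution (RuCl(p-cymene)(TsDPEN), antipode chosen for 2R, HCO2H/Et3N) should give the syn product ethyl (2R,3S)-3-[3,5-dimethoxy-4-(triisopropylsilyloxy)phenyl]-3-hydroxy-2-[2-hydroxy-4-(methoxycarbonyl)phenoxy]propanoate F4.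
- Catalytic TsOH in CH2Cl2 closes the dioxane through the benzylic cation, with the fixed C8 centre steering C7 to the trans ester 9.

Step 2.
- What may go wrong: exchange with the electron-poor catechol may be slow or stall at an unfavourable equilibrium, and the silyl ether may be lost during prolonged acidic reflux.
- Fallback: this replaces equilibrium-driven exchange by silicon-driven acetalisation at low temperature. It sets out from 3 and 2 and comes back at 5.
- 3 is persilylated with HN(SiMe3)2 to methyl 3,4-bis(trimethylsilyloxy)benzoate F5.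
- F5 is condensed directly with aldehyde 2 under Noyori acetalisation conditions (TMSOTf cat., CH2Cl2, −78 to −20 °C), where formation of a Si–O–Si bond supplies the driving force.

Step 6.
- What may go wrong: the electron-rich aldehyde may react sluggishly, and the enal product may undergo a second olefination.
- Fallback: this homologates at the ester oxidation level, where no second olefination is possible, and then adjusts the oxidation state. It sets out from 11 and comes back at 13.
- Ph3P=CHCO2Et (CH2Cl2, rt) should give ethyl (2E)-3-{(2S,3S)-3-[3,5-dimethoxy-4-(triisopropylsilyloxy)phenyl]-2-(hydroxymethyl)-2,3-dihydro-1,4-benzodioxin-6-yl}prop-2-enoate F6.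
- iBu2AlH (CH2Cl2, −78 °C) reduces it to (2E)-3-{(2S,3S)-3-[3,5-dimethoxy-4-(triisopropylsilyloxy)phenyl]-2-(hydroxymethyl)-2,3-dihydro-1,4-benzodioxin-6-yl}prop-2-en-1-ol F7.
- MnO2 oxidises only the allylic alcohol to 13.

**Further compounds**
F1 | step 3 | ethyl 3-[3,5-dimethoxy-4-(triisopropylsilyloxy)phenyl]-3-oxopropanoate | CCOC(=O)CC(=O)c1cc(OC)c(O[Si](C(C)C)(C(C)C)C(C)C)c(OC)c1
F2 | step 3 | ethyl 2-bromo-3-[3,5-dimethoxy-4-(triisopropylsilyloxy)phenyl]-3-oxopropanoate (racemic) | CCOC(=O)C(Br)C(=O)c1cc(OC)c(O[Si](C(C)C)(C(C)C)C(C)C)c(OC)c1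
F3 | step 3 | methyl 4-({1-ethoxy-3-[3,5-dimethoxy-4-(triisopropylsilyloxy)phenyl]-1,3-dioxopropan-2-yl}oxy)-3-hydroxybenzoate (racemic, labile) | CCOC(=O)C(Oc1ccc(C(=O)OC)cc1O)C(=O)c1cc(OC)c(O[Si](C(C)C)(C(C)C)C(C)C)c(OC)c1
F4 | step 3 | ethyl (2R,3S)-3-[3,5-dimethoxy-4-(triisopropylsilyloxy)phenyl]-3-hydroxy-2-[2-hydroxy-4-(methoxycarbonyl)phenoxy]propanoate | CCOC(=O)[C@H](Oc1ccc(C(=O)OC)cc1O)[C@@H](O)c1cc(OC)c(O[Si](C(C)C)(C(C)C)C(C)C)c(OC)c1
F5 | step 2 | methyl 3,4-bis(trimethylsilyloxy)benzoate | COC(=O)c1ccc(O[Si](C)(C)C)c(O[Si](C)(C)C)c1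
F6 | step 6 | ethyl (2E)-3-{(2S,3S)-3-[3,5-dimethoxy-4-(triisopropylsilyloxy)phenyl]-2-(hydroxymethyl)-2,3-dihydro-1,4-benzodioxin-6-yl}prop-2-enoate | COc1cc([C@@H]2Oc3cc(/C=C/C(=O)OCC)ccc3O[C@H]2CO)cc(OC)c1O[Si](C(C)C)(C(C)C)C(C)C
F7 | step 6 | (2E)-3-{(2S,3S)-3-[3,5-dimethoxy-4-(triisopropylsilyloxy)phenyl]-2-(hydroxymethyl)-2,3-dihydro-1,4-benzodioxin-6-yl}prop-2-en-1-ol | COc1cc([C@@H]2Oc3cc(/C=C/CO)ccc3O[C@H]2CO)cc(OC)c1O[Si](C(C)C)(C(C)C)C(C)C
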